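The route rests on cutting the acyloin unit of ring C, the C3(OH)–C4(=O) bond of the chroman-4-one, by umpolung. A chiral triazolylidene turns the ring A aldehyde (future C4) into an acyl anion that closes ring C onto a ketone at C3. This ketone carries a benzyl ester as traceless activator: it keeps the carbene off C3, raises electrophilicity and makes C2–H so acidic that a racemic precursor converges on one enantiomer (dynamic kinetic resolution). The precursor is an open-chain, racemic 2-formylaryl ether of a benzyl 3-aryl-2-oxopropanoate. One hydrogenolysis then removes four benzyl groups, expels CO2 and sets C3 trans to C2. Selective O7 alkylation finishes.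

Key step: step 5

Which enantiomer of the triazolium salt favours the (2R) series is to be established on the first run. Both antipodes of the salt are equally available.

Step 1
Reactants: 1 2,4,6-trihydroxybenzaldehyde
Product: 2 2,4-bis(benzyloxy)-6-hydroxybenzaldehyde
Conditions: BnBr (2.05 equiv), K2CO3 (2.2 equiv), DMF, 23 °C
Reagents that add atoms: benzyl bromide, BrCc1ccccc1
Why: Williamson etherification under weak base, in which the hydroxyl that stays hydrogen-bonded to the formyl oxygen is the least nucleophilic, so benzylation should stop at the diether.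

Step 2
Reactants: 3 4-(benzyloxy)benzaldehyde; 4 benzyl chloroacetate
Product: 5 (±)-benzyl 3-[4-(benzyloxy)phenyl]oxirane-2-carboxylate (mainly trans)
Conditions: NaN(SiMe3)2 (1.1 equiv), THF, −78 °C to 23 °C
Reagents that add atoms: none
Why: Darzens glycidic ester condensation (aldol addition of the chloroacetate enolate, then intramolecular SN2); the racemic epoxide is used as it is because step 4 erases one of its stereocentres and makes the other labile.

Step 3
Reactants: 2 2,4-bis(benzyloxy)-6-hydroxybenzaldehyde; 5 (±)-benzyl 3-[4-(benzyloxy)phenyl]oxirane-2-carboxylate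
Product: 6 (±)-benzyl 3-[3,5-bis(benzyloxy)-2-formylphenoxy]-3-[4-(benzyloxy)phenyl]-2-hydroxypropanoate (diastereomer mixture)
Conditions: Cs2CO3 (20 mol %), DMF, 60 °C
Reagents that add atoms: none
Why: Base-catalysed SN2 opening of an aryl glycidate by a phenoxide, directed to the benzylic carbon because the 4-benzyloxyphenyl group loosens that C–O bond and the ester deactivates the neighbouring carbon; the stereoisomer mixture is of no consequence.

Step 4
Reactants: 6 (±)-benzyl 3-[3,5-bis(benzyloxy)-2-formylphenoxy]-3-[4-(benzyloxy)phenyl]-2-hydroxypropanoate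
Product: 7 (±)-benzyl 3-[3,5-bis(benzyloxy)-2-formylphenoxy]-3-[4-(benzyloxy)phenyl]-2-oxopropanoate
Conditions: Dess–Martin periodinane (1.2 equiv), CH2Cl2, 0 °C to 23 °C
Reagents that add atoms: none
Why: Dess–Martin oxidation of the secondary carbinol under near-neutral conditions leaves the aryl aldehyde, benzyl ethers and ester untouched and gives the alpha-keto ester whose remaining stereocentre is labile, as planned.

Step 5
Reactants: 7 (±)-benzyl 3-[3,5-bis(benzyloxy)-2-formylphenoxy]-3-[4-(benzyloxy)phenyl]-2-oxopropanoate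
Product: 9 benzyl (2R,3R)-5,7-bis(benzyloxy)-2-[4-(benzyloxy)phenyl]-3-hydroxy-4-oxochromane-3-carboxylate, via Breslow enaminol 8 (not isolated)
Conditions: cis-2-(pentafluorophenyl)-5a,10b-dihydro-4H,6H-indeno[2,1-b][1,2,4]triazolo[4,3-d][1,4]oxazin-2-ium tetrafluoroborate (15 mol %, its enantiomer chosen for the 2R product), Et3N (30 mol %), 4 Å molecular sieves, toluene, argon, 25 °C
Reagents that add atoms: none
Why: The triazolylidene adds to the only aldehyde of 7 and a proton shift gives the acyl-anion equivalent 8, whose nucleophilic C4 attacks the ketone carbon C3 of the alpha-keto ester, after which proton transfer and loss of the carbene release the C4 ketone and the C3 tertiary carbinol. This is the carbene-catalysed intramolecular crossed aldehyde–ketone benzoin reaction, known for turning 2-(2-oxoalkoxy)benzaldehydes into 3-hydroxychroman-4-ones, combined with the dynamic kinetic resolution known for beta-stereogenic alpha-keto esters in carbene-catalysed benzoin additions. Ring C closes in a 6-exo-trig mode (C4 onto the C3=O carbon, oxygen exocyclic). C2 is set by dynamic kinetic resolution, because its C–H is benzylic, alpha to the ketone and alpha to oxygen, so Et3N interconverts the two antipodes by reversible enolisation faster than they cyclise and the chiral carbene should consume the (2R) antipode; C3 is set by the catalyst-controlled face of attack on the ketone in a half-chair with the 2-aryl group pseudo-equatorial, is drawn with OH trans to the aryl group, and is of no consequence because step 6 erases it. The selectivity needed is the choice of carbonyl that becomes the acyl anion, and the design secures it, since a ketone cannot form an enaminol, whereas a free aldehyde at C3 would compete for the carbene and then expel the aryloxide; the ester also makes C3 electrophilic enough to trap the hindered, electron-rich enaminol. The competing aldol closure of C2 onto the aldehyde cannot be followed by dehydration and so stays reversible, while the quaternary C3 of 9 blocks retro-oxa-Michael opening and freezes C2.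

Step 6
Reactants: 9 benzyl (2R,3R)-5,7-bis(benzyloxy)-2-[4-(benzyloxy)phenyl]-3-hydroxy-4-oxochromane-3-carboxylate
Product: 12 (2R,3R)-3,5,7-trihydroxy-2-(4-hydroxyphenyl)chroman-4-one [(+)-aromadendrin], via keto acid 10 (not isolated), via enediol 11 (not isolated)
Conditions: H2 (1 atm), Pd/C, EtOAc–MeOH, AcOH (cat.), 23 °C; then 40 °C under argon
Reagents that add atoms: none
Why: Hydrogenolysis of three benzyl ethers and the benzyl ester frees the alpha-hydroxy-beta-keto acid 10, which should decarboxylate as acetolactate does to enediol 11, and ketonisation to the chelated aryl ketone sets C3 under control of the fixed C2 centre, the diequatorial 2,3-trans isomer being the thermodynamic product to which any cis epimer equilibrates through 11.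

Step 7
Reactants: 13 2-methyl-2-vinyloxirane (isoprene monoxide)
Product: 14 (E)-4-chloro-2-methylbut-2-en-1-ol
Conditions: TiCl4 (1.1 equiv), CH2Cl2, −85 °C; then H2O
Reagents that add atoms: titanium tetrachloride, Cl[Ti](Cl)(Cl)Cl
Why: Lewis-acid-promoted SN2′ opening of the vinyl oxirane by chloride, which at low temperature should place the titanium-bound CH2O group trans to the new CH2Cl group and so give the E alkene.

Step 8
Reactants: 12 (+)-aromadendrin; 14 (E)-4-chloro-2-methylbut-2-en-1-ol
Product: 15 (2R,3R)-3,5-dihydroxy-7-{[(2E)-4-hydroxy-3-methylbut-2-en-1-yl]oxy}-2-(4-hydroxyphenyl)chroman-4-one (target)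
Conditions: K2CO3 (1.05 equiv), DMF, argon, 23 °C
Reagents that add atoms: none
Why: Williamson etherification with one equivalent of weak base, in which O7–H (para to the C4 carbonyl, a vinylogous acid) is the most acidic hydroxyl, O5–H is chelated, O4′–H is clearly less acidic and the aliphatic hydroxyls stay protonated, so the primary allylic chloride should be taken up at O7 by SN2 without change at C2, C3 or the alkene.

Compound list

1 | 2,4,6-trihydroxybenzaldehyde | O=Cc1c(O)cc(O)cc1O | starting material
2 | 2,4-bis(benzyloxy)-6-hydroxybenzaldehyde | O=Cc1c(O)cc(OCc2ccccc2)cc1OCc1ccccc1 | intermediate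
3 | 4-(benzyloxy)benzaldehyde | O=Cc1ccc(OCc2ccccc2)cc1 | starting material
4 | benzyl chloroacetate | ClCC(=O)OCc1ccccc1 | starting material
5 | (±)-benzyl 3-[4-(benzyloxy)phenyl]oxirane-2-carboxylate (racemic, mainly trans) | O=C(OCc1ccccc1)C1OC1c1ccc(OCc2ccccc2)cc1 | intermediate
6 | (±)-benzyl 3-[3,5-bis(benzyloxy)-2-formylphenoxy]-3-[4-(benzyloxy)phenyl]-2-hydroxypropanoate (racemic diastereomer mixture) | O=Cc1c(OCc2ccccc2)cc(OCc2ccccc2)cc1OC(c1ccc(OCc2ccccc2)cc1)C(O)C(=O)OCc1ccccc1 | intermediate
7 | (±)-benzyl 3-[3,5-bis(benzyloxy)-2-formylphenoxy]-3-[4-(benzyloxy)phenyl]-2-oxopropanoate (racemic, configurationally labile) | O=Cc1c(OCc2ccccc2)cc(OCc2ccccc2)cc1OC(c1ccc(OCc2ccccc2)cc1)C(=O)C(=O)OCc1ccccc1 | intermediate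
8 | Breslow enaminol: the former formyl carbon of 7 bears OH and is doubly bonded to the carbene carbon of the cis-fused triazolylidene (configuration of the catalyst not encoded in the SMILES) | OC(=C1N(c2c(F)c(F)c(F)c(F)c2F)N=C2COC3Cc4ccccc4C3N12)c1c(OCc2ccccc2)cc(OCc2ccccc2)cc1OC(c1ccc(OCc2ccccc2)cc1)C(=O)C(=O)OCc1ccccc1 | intermediate
9 | benzyl (2R,3R)-5,7-bis(benzyloxy)-2-[4-(benzyloxy)phenyl]-3-hydroxy-4-oxochromane-3-carboxylate | c1ccccc1COc1cc(OCc3ccccc3)c2c(c1)O[C@H](c1ccc(OCc3ccccc3)cc1)[C@@](C(=O)OCc1ccccc1)(O)C2=O | intermediate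
10 | (2R,3R)-3,5,7-trihydroxy-2-(4-hydroxyphenyl)-4-oxochromane-3-carboxylic acid | Oc1cc(O)c2c(c1)O[C@H](c1ccc(O)cc1)[C@@](C(=O)O)(O)C2=O | intermediate
11 | (2R)-2-(4-hydroxyphenyl)-2H-chromene-3,4,5,7-tetrol (enediol) | Oc1cc(O)c2c(c1)O[C@H](c1ccc(O)cc1)C(O)=C2O | intermediate
12 | (2R,3R)-3,5,7-trihydroxy-2-(4-hydroxyphenyl)chroman-4-one, (+)-aromadendrin | Oc1cc(O)c2c(c1)O[C@H](c1ccc(O)cc1)[C@@H](O)C2=O | intermediate
13 | 2-methyl-2-vinyloxirane | C=CC1(C)CO1 | starting material
14 | (E)-4-chloro-2-methylbut-2-en-1-ol | C/C(=C\CCl)CO | intermediate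
15 | (2R,3R)-3,5-dihydroxy-7-{[(2E)-4-hydroxy-3-methylbut-2-en-1-yl]oxy}-2-(4-hydroxyphenyl)chroman-4-one | C/C(=C\COc1cc(O)c2c(c1)O[C@H](c1ccc(O)cc1)[C@@H](O)C2=O)CO | target

Total step count: 8. Longest linear sequence: 6 steps (steps 1, 3, 4, 5, 6 and 8 from compound 1; equally steps 2, 3, 4, 5, 6 and 8 from compounds 3 and 4).

Steps most likely to fail

Step 5.
- **What may go wrong:** Carbene addition to the doubly ortho-oxygenated, electron-rich aldehyde may be slow, so that reversible aldol closure and decay of the labile keto ester take over. The catalyst may also discriminate poorly between the two interconverting antipodes.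
- **Fallback:** The same C3–C4 bond is closed as an alkene by ring-closing metathesis, with C2 set beforehand. The fallback sets out from 3 and 2 and comes back at 12.
- Horner–Wadsworth–Emmons olefination of 3 (triethyl phosphonoacetate, NaH, THF) gives ethyl (E)-3-[4-(benzyloxy)phenyl]acrylate F1.
- i-Bu2AlH reduces it to (E)-3-[4-(benzyloxy)phenyl]prop-2-en-1-ol F2, and methyl chloroformate with pyridine gives (E)-3-[4-(benzyloxy)phenyl]prop-2-enyl methyl carbonate F3.
- Iridium-catalysed asymmetric allylic etherification joins the lithium phenoxide of 2 with F3. It uses [Ir(cod)Cl]2 and O,O′-(1,1′-binaphthalene-2,2′-diyl) N,N-bis(1-phenylethyl)phosphoramidite, with the antipode chosen for the S ether. The product is the branched ether 2,4-bis(benzyloxy)-6-{(1S)-1-[4-(benzyloxy)phenyl]prop-2-enyloxy}benzaldehyde F4.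
- Wittig methylenation gives 1,5-bis(benzyloxy)-3-{(1S)-1-[4-(benzyloxy)phenyl]prop-2-enyloxy}-2-vinylbenzene F5.
- The second-generation Grubbs catalyst (CH2Cl2, 40 °C) closes (2S)-5,7-bis(benzyloxy)-2-[4-(benzyloxy)phenyl]-2H-chromene F6.
- OsO4 with N-methylmorpholine N-oxide adds anti to the 2-aryl group to give (2R,3S,4S)-5,7-bis(benzyloxy)-2-[4-(benzyloxy)phenyl]chromane-3,4-diol F7.
- 2,3-Dichloro-5,6-dicyano-1,4-benzoquinone oxidises only the electron-rich benzylic C4 carbinol to (2R,3R)-5,7-bis(benzyloxy)-2-[4-(benzyloxy)phenyl]-3-hydroxychroman-4-one F8.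
- Hydrogenolysis (H2, Pd/C) gives 12.

Step 3.
- **What may go wrong:** The glycidate may isomerise under base, or the epoxide may be attacked at the wrong carbon, before the weakly nucleophilic, chelated phenoxide engages the benzylic carbon.
- **Fallback:** The aryl ether is made by displacement of an alpha-keto bromide instead of epoxide opening. The fallback sets out from 5 and 2 and comes back at 7, bypassing 6 and step 4.
- BF3·OEt2-catalysed Meinwald-type rearrangement of 5 (1,2-hydride shift to the benzylic cation) gives benzyl 3-[4-(benzyloxy)phenyl]-2-oxopropanoate F9.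
- N-Bromosuccinimide brominates its enol to benzyl 3-bromo-3-[4-(benzyloxy)phenyl]-2-oxopropanoate F10.
- The potassium phenoxide of 2 (K2CO3, acetone, 23 °C) displaces the bromide by SN2 to give 7.

Step 8.
- **What may go wrong:** Alkylation may compete at O4′ or at ring A carbon. Base may also open ring C, with loss of configuration at C2, or promote air oxidation.
- **Fallback:** A neutral Tsuji–Trost etherification sets out from 12 and 13 and comes back at 15.
- With Pd(PPh3)4 (a zerovalent palladium complex) in THF at 23 °C, 13 ionises to a π-allyl alkoxide. This alkoxide deprotonates only the most acidic hydroxyl, O7–H.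
- The resulting phenoxide attacks the unsubstituted allyl terminus (1,4-opening). No external base is present and step 7 is not needed.

Further compounds

F1 | step 5 | ethyl (E)-3-[4-(benzyloxy)phenyl]acrylate | CCOC(=O)/C=C/c1ccc(OCc2ccccc2)cc1
F2 | step 5 | (E)-3-[4-(benzyloxy)phenyl]prop-2-en-1-ol | OC/C=C/c1ccc(OCc2ccccc2)cc1
F3 | step 5 | (E)-3-[4-(benzyloxy)phenyl]prop-2-enyl methyl carbonate | COC(=O)OC/C=C/c1ccc(OCc2ccccc2)cc1
F4 | step 5 | 2,4-bis(benzyloxy)-6-{(1S)-1-[4-(benzyloxy)phenyl]prop-2-enyloxy}benzaldehyde | O=Cc1c(OCc2ccccc2)cc(OCc2ccccc2)cc1O[C@H](c1ccc(OCc2ccccc2)cc1)C=C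
F5 | step 5 | 1,5-bis(benzyloxy)-3-{(1S)-1-[4-(benzyloxy)phenyl]prop-2-enyloxy}-2-vinylbenzene | C=Cc1c(OCc2ccccc2)cc(OCc2ccccc2)cc1O[C@H](c1ccc(OCc2ccccc2)cc1)C=C
F6 | step 5 | (2S)-5,7-bis(benzyloxy)-2-[4-(benzyloxy)phenyl]-2H-chromene | c1ccccc1COc1cc(OCc3ccccc3)c2c(c1)O[C@H](c1ccc(OCc3ccccc3)cc1)C=C2
F7 | step 5 | (2R,3S,4S)-5,7-bis(benzyloxy)-2-[4-(benzyloxy)phenyl]chromane-3,4-diol | c1ccccc1COc1cc(OCc3ccccc3)c2c(c1)O[C@H](c1ccc(OCc3ccccc3)cc1)[C@@H](O)[C@H]2O
F8 | step 5 | (2R,3R)-5,7-bis(benzyloxy)-2-[4-(benzyloxy)phenyl]-3-hydroxychroman-4-one | c1ccccc1COc1cc(OCc3ccccc3)c2c(c1)O[C@H](c1ccc(OCc3ccccc3)cc1)[C@@H](O)C2=O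
F9 | step 3 | benzyl 3-[4-(benzyloxy)phenyl]-2-oxopropanoate | O=C(Cc1ccc(OCc2ccccc2)cc1)C(=O)OCc1ccccc1
F10 | step 3 | benzyl 3-bromo-3-[4-(benzyloxy)phenyl]-2-oxopropanoate | O=C(C(Br)c1ccc(OCc2ccccc2)cc1)C(=O)OCc1ccccc1
F0 | step 8 | none | none
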